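In a one-step world, target gained equals substrate lost. But in epsilon at 5.00 min the substrate has lost 87.2% and the target stands at 52.7%, so the substrate splits.

all flasks: substrate 24 mM

|  | first nucleophile | second nucleophile | remark | time |
|---|---|---|---|---|
| epsilon | 24 mM | 14.4 mM (fed, over 12 min) | run made earlier |  |
| theta | 96 mM | 14.4 mM (fed, over 12 min) | run made earlier |  |
| gamma | 48 mM | 29 mM (fed, over 12 min) | run made earlier |  |
| flask | 48.0 mM | 14.4 mM (fed, over 12 min) |  | 40 min |

| run | time / min | target / % | substrate / % |
|---|---|---|---|
| epsilon | 2.00 | 37.5 | 44.8 |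
| epsilon | 5.00 | 52.7 | 12.8 |
| epsilon | 15.0 | 50.2 | 0 |
| epsilon | 40.0 | 45.3 | 0 |
| theta | 2.00 | 49.8 | 45.2 |
| theta | 5.00 | 71.9 | 12.9 |
| theta | 15.0 | 71.4 | 0.6 |
| theta | 40.0 | 64.6 | 0 |
| gamma | 2.00 | 43.9 | 43.6 |
| gamma | 5.00 | 62.0 | 13.1 |
| gamma | 15.0 | 59.0 | 0 |
| gamma | 40.0 | 55.1 | 0 |

(each reading ± 0.5 percentage points)

* time up to 40 min at which target stands highest
* the amount of target, in percent of the substrate charged, at that time

- the numbers in the tables scatter with a standard deviation of 0.5 percentage points

The substrate reads 12.8%, 12.9% and 13.1% at that time, although c(first nucleophile) runs from 24 mM to 96 mM. So we take its loss as the rate-limiting step, with 0.411 min⁻¹ read from epsilon, and look at the split. Target per substrate lost reads 60.4% in epsilon and 82.5% in theta. Those shares give 15.7 mM and 20.3 mM for c(first nucleophile) times the ratio of other losses to target. This is the level at which target and the rest take equal parts. The two differ, but we freeze their mean as the even-split level h, 18.0 mM. The share is then c/(c+h), which for the flask gives 72.7%.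

The forecast says 65.5% at 7 min: “Remaining substrate adds about 3 points by 7 min”. Our share times the substrate lost by that time gives 68.6% of the charge, higher than the forecast.

    first nucleophile → decomposed reagent (k = 4.20 × 10⁻⁴ s⁻¹)
    substrate → intermediate (k = 0.00680 s⁻¹)
    intermediate → solvolysis product (k = 0.0270 s⁻¹)
    target ⇌ isomer of the product (K = 0.370, k = 5.10 × 10⁻⁴ s⁻¹)
    first nucleophile + intermediate → target (k = 5.20 M⁻¹ s⁻¹)
    second nucleophile + intermediate → other capture product (k = 7.60 M⁻¹ s⁻¹)

The flask peaks at 67.4% at 7.30 min, and its target is down to 58.3% at 40.0 min. At the peak the flask holds 5.10% substrate, so h reads 19.6 mM against the frozen 18.0 mM. A neighbour flask, like this one but charged with 58 mM of second nucleophile, has a best of 57.2%, lower than the forecast's figure. Reckoned on the whole charge, h is 23.2 mM in the flask and 36.0 mM in that neighbour, larger.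

The readings stem from a simulated flask with made-up constants; scatter was added.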